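The route cuts the bond between benzylic C1 of the tetralin (C1 carries the side chain, C4 the methyl, C8 the CO2H) and the side-chain CH(CH3) carbon. One stereospecific lithiation–borylation joins the halves: the α-lithiated carbamate of a cis-4-methyl-1-tetralol (C1 bears O instead of H) captures an enantiopure secondary boronic ester carrying the whole side chain, and a 1,2-metallate shift expels the carbamate to give a tertiary benzylic boronic ester. The step exploits benzylic C1 beside aromatic C8a: the C1–O bond acidifies C1–H, holds its configuration and then leaves, so both new stereocentres are reagent-controlled. Protodeboronation, C8 bromination/carboxylation, O-demethylation and esterification follow.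

Key step: step 11

Remark: tetralin numbering is used throughout (C1 = ring CH with the side chain, C4 = ring CH with CH3, C5 = C–O, C8 = C–CO2H, C4a/C8a = ring-fusion carbons). Compounds 1, 2, 8, 10, 15 and 27 are taken as purchasable. The sense of induction of the Ir catalyst in step 2 is assigned by analogy, and the ligand enantiomer that gives the R acid is used.

Step 1
Reactants: 1 1-(2-methoxyphenyl)ethan-1-one; 2 (2-carboxyethyl)triphenylphosphonium bromide
Product: 3 (E)-4-(2-methoxyphenyl)pent-3-enoic acid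
Conditions: KOt-Bu (2.2 equiv), THF, 0 °C to reflux; then aq HCl; crystallisation of the E acid
Reagents that add atoms: none
Why: Wittig olefination: the ylide–carboxylate generated with two equivalents of base should add to the aryl methyl ketone and give the β,γ-unsaturated acid mainly as the E isomer (aryl trans to CH2CO2H), which is purified by crystallisation.

Step 2
Reactants: 3 (E)-4-(2-methoxyphenyl)pent-3-enoic acid
Product: 4 (R)-4-(2-methoxyphenyl)pentanoic acid
Conditions: H2 (6 atm), [Ir(cod)(SIPHOX)]BArF (1 mol%), Et3N (0.5 equiv), MeOH, rt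
Reagents that add atoms: none
Why: Carboxylate-directed iridium-catalysed asymmetric hydrogenation of a β,γ-unsaturated acid, in which the chiral spiro P,N ligand selects the alkene face and sets the benzylic stereocentre (later C4) as R.

Step 3
Reactants: 4 (R)-4-(2-methoxyphenyl)pentanoic acid
Product: 5 (R)-5-methoxy-4-methyl-3,4-dihydronaphthalen-1(2H)-one
Conditions: PPA, 80 °C
Reagents that add atoms: none
Why: Intramolecular Friedel–Crafts acylation at the only free position ortho to the side chain should close the six-membered ketone without touching the stereocentre.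

Step 4
Reactants: 5 (R)-5-methoxy-4-methyl-3,4-dihydronaphthalen-1(2H)-one
Product: 6 (1S,4R)-5-methoxy-4-methyl-1,2,3,4-tetrahydronaphthalen-1-ol
Conditions: RuCl(p-cymene)[(S,S)-TsDPEN] (1 mol%), HCO2H/Et3N 5:2, 40 °C
Reagents that add atoms: none
Why: Noyori asymmetric transfer hydrogenation: the (S,S)-catalyst should deliver hydride to the face that gives the 1S carbinol, as it does for 1-tetralone, which with C4 fixed as R is the cis alcohol (OH and CH3 on the same face).

Step 5
Reactants: 6 (1S,4R)-5-methoxy-4-methyl-1,2,3,4-tetrahydronaphthalen-1-ol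
Product: 7 (1S,4R)-5-methoxy-4-methyl-1,2,3,4-tetrahydronaphthalen-1-yl N,N-diisopropylcarbamate
Conditions: i-Pr2NCOCl, Et3N, CH2Cl2, reflux
Reagents that add atoms: N,N-diisopropylcarbamoyl chloride CC(C)N(C(C)C)C(Cl)=O
Why: O-Carbamoylation of the secondary benzylic alcohol installs the directing and leaving group with retention, because no bond to C1 is broken.

Step 6
Reactants: 8 (S)-3-bromo-2-methylpropan-1-ol
Product: 9 (S)-(3-bromo-2-methylpropoxy)(tert-butyl)dimethylsilane
Conditions: TBSCl, imidazole, DMF, rt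
Reagents that add atoms: tert-butyldimethylsilyl chloride CC(C)(C)[Si](C)(C)Cl
Why: Standard silyl ether formation protects the primary alcohol against the organometallic steps that follow.

Step 7
Reactants: 9 (S)-(3-bromo-2-methylpropoxy)(tert-butyl)dimethylsilane; 10 allylmagnesium bromide
Product: 11 (R)-tert-butyldimethyl[(2-methylhex-5-en-1-yl)oxy]silane
Conditions: CuI (10 mol%), THF, 0 °C to rt
Reagents that add atoms: none
Why: Copper-catalysed sp3–sp3 cross-coupling (Kumada type) of the primary bromide with the allyl Grignard reagent extends the chain by three carbons and leaves the β-stereocentre untouched.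

Step 8
Reactants: 11 (R)-tert-butyldimethyl[(2-methylhex-5-en-1-yl)oxy]silane
Product: 13 (R)-6-(tert-butyldimethylsilyloxy)-5-methylhexan-1-ol, via B-alkyl-9-BBN adduct 12 (not isolated)
Conditions: 9-BBN, THF, rt; then NaOH, H2O2, 0 °C to rt
Reagents that add atoms: hydrogen peroxide OO
Why: Hydroboration–oxidation with the bulky 9-BBN is anti-Markovnikov on the terminal alkene and gives the primary alcohol.

Step 9
Reactants: 13 (R)-6-(tert-butyldimethylsilyloxy)-5-methylhexan-1-ol
Product: 14 (R)-6-(tert-butyldimethylsilyloxy)-5-methylhexyl N,N-diisopropylcarbamate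
Conditions: i-Pr2NCOCl, Et3N, CH2Cl2, reflux
Reagents that add atoms: N,N-diisopropylcarbamoyl chloride CC(C)N(C(C)C)C(Cl)=O
Why: O-Carbamoylation of the primary alcohol gives the Hoppe-type carbamate needed for directed α-lithiation.

Step 10
Reactants: 14 (R)-6-(tert-butyldimethylsilyloxy)-5-methylhexyl N,N-diisopropylcarbamate; 15 2,4,4,5,5-pentamethyl-1,3,2-dioxaborolane (MeBpin)
Product: 18 tert-butyldimethyl{[(2R,6S)-2-methyl-6-(4,4,5,5-tetramethyl-1,3,2-dioxaborolan-2-yl)heptyl]oxy}silane, via lithiated carbamate 16 (not isolated), via boronate complex 17 (not isolated)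
Conditions: s-BuLi, (−)-sparteine, Et2O, −78 °C, 5 h; 15, −78 °C; then MgBr2·OEt2, reflux
Reagents that add atoms: none
Why: Hoppe sparteine-mediated deprotonation removes the pro-S α-hydrogen, and the lithiation–borylation sequence (retentive borylation, then Matteson-type 1,2-migration of methyl with inversion) should give the S boronic ester by reagent control.

Step 11
Reactants: 7 (1S,4R)-5-methoxy-4-methyl-1,2,3,4-tetrahydronaphthalen-1-yl N,N-diisopropylcarbamate; 18 tert-butyldimethyl{[(2R,6S)-2-methyl-6-(4,4,5,5-tetramethyl-1,3,2-dioxaborolan-2-yl)heptyl]oxy}silane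
Product: 21 tert-butyl{[(2R,6S)-6-[(1S,4R)-5-methoxy-4-methyl-1-(4,4,5,5-tetramethyl-1,3,2-dioxaborolan-2-yl)-1,2,3,4-tetrahydronaphthalen-1-yl]-2-methylheptyl]oxy}dimethylsilane, via lithiated carbamate 19 (not isolated), via boronate complex 20 (not isolated)
Conditions: s-BuLi, Et2O, −78 °C, 1 h; 18 in Et2O, −78 °C, 3 h; then MgBr2 in MeOH, −78 °C to rt
Reagents that add atoms: none
Why: s-BuLi removes the benzylic C1–H of 7 (α to oxygen, directed by the carbamate C=O) with retention to give the configurationally stable lithium compound 19, which is borylated by 18 with retention to the boronate 20; on warming with MgBr2/MeOH the secondary alkyl group migrates from boron to C1 antiperiplanar to the departing carbamate. The closest known reaction type is the lithiation–borylation (1,2-metallate rearrangement) of secondary benzylic carbamates with secondary boronic esters, the established way to vicinal tertiary benzylic stereocentres; no ring is closed. C1: inversion at the migration terminus puts the side chain on the face opposite the former C–O bond, i.e. trans to the C4 methyl because 7 is the cis carbamate, and leaves boron on the face later taken by H. Side-chain CH(CH3): the migrating carbon keeps its configuration, so it is S as in 18. The step needs full stereochemical fidelity with two hindered partners; MgBr2/MeOH speeds migration relative to dissociation of 20, and C8 is still unsubstituted so that no peri strain builds up at the quaternary C1.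

Step 12
Reactants: 21 tert-butyl{[(2R,6S)-6-[(1S,4R)-5-methoxy-4-methyl-1-(4,4,5,5-tetramethyl-1,3,2-dioxaborolan-2-yl)-1,2,3,4-tetrahydronaphthalen-1-yl]-2-methylheptyl]oxy}dimethylsilane
Product: 22 (2R,6S)-6-[(1S,4R)-5-methoxy-4-methyl-1,2,3,4-tetrahydronaphthalen-1-yl]-2-methylheptan-1-ol
Conditions: TBAF·3H2O, toluene, 45 °C; then THF, rt
Reagents that add atoms: none
Why: Fluoride- and water-promoted protodeboronation of tertiary benzylic pinacol boronic esters is stereoretentive, so H takes the face that boron held (cis to the C4 methyl) and C1 becomes S, while the same fluoride source cleaves the primary silyl ether.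

Step 13
Reactants: 22 (2R,6S)-6-[(1S,4R)-5-methoxy-4-methyl-1,2,3,4-tetrahydronaphthalen-1-yl]-2-methylheptan-1-ol
Product: 23 (2R,6S)-6-[(1S,4R)-8-bromo-5-methoxy-4-methyl-1,2,3,4-tetrahydronaphthalen-1-yl]-2-methylheptan-1-ol
Conditions: NBS, MeCN, −10 °C to rt, dark
Reagents that add atoms: N-bromosuccinimide O=C1CCC(=O)N1Br
Why: Electrophilic aromatic substitution: NBS in acetonitrile brominates anisoles para to the methoxy group, here at C8, and the pseudoaxial side chain on C1 should not block the in-plane attack.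

Step 14
Reactants: 23 (2R,6S)-6-[(1S,4R)-8-bromo-5-methoxy-4-methyl-1,2,3,4-tetrahydronaphthalen-1-yl]-2-methylheptan-1-ol
Product: 25 (5R,8S)-8-[(2S,6R)-7-hydroxy-6-methylheptan-2-yl]-4-methoxy-5-methyl-5,6,7,8-tetrahydronaphthalene-1-carboxylic acid, via dilithio species 24 (not isolated)
Conditions: t-BuLi (3.2 equiv), THF, −78 °C; CO2; then aq HCl
Reagents that add atoms: carbon dioxide O=C=O
Why: Bromine–lithium exchange (one extra equivalent of t-BuLi deprotonates the alcohol) and carboxylation of the aryllithium with CO2 install the C8 carboxyl group.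

Step 15
Reactants: 25 (5R,8S)-8-[(2S,6R)-7-hydroxy-6-methylheptan-2-yl]-4-methoxy-5-methyl-5,6,7,8-tetrahydronaphthalene-1-carboxylic acid
Product: 26 (5R,8S)-4-hydroxy-8-[(2S,6R)-7-hydroxy-6-methylheptan-2-yl]-5-methyl-5,6,7,8-tetrahydronaphthalene-1-carboxylic acid
Conditions: NaSEt, DMF, 120 °C; then aq HCl
Reagents that add atoms: none
Why: SN2 O-demethylation by ethanethiolate at the methyl group, helped by the para carboxylate as electron sink, frees the phenol without affecting the alcohol or the stereocentres.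

Step 16
Reactants: 26 (5R,8S)-4-hydroxy-8-[(2S,6R)-7-hydroxy-6-methylheptan-2-yl]-5-methyl-5,6,7,8-tetrahydronaphthalene-1-carboxylic acid; 27 4-methylpent-3-enoic acid
Product: 28 (5R,8S)-4-hydroxy-5-methyl-8-[(2S,6R)-6-methyl-7-(4-methylpent-3-enoyloxy)heptan-2-yl]-5,6,7,8-tetrahydronaphthalene-1-carboxylic acid
Conditions: Novozym 435 (immobilised CAL-B), 27 (3 equiv), 4 Å MS, toluene, 45 °C
Reagents that add atoms: none
Why: Lipase-catalysed esterification: CAL-B acylates primary aliphatic alcohols but accepts neither the phenol as nucleophile nor the hindered aryl carboxylic acid as acyl donor, so only the side-chain alcohol should be esterified.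

Compound list
1 | 1-(2-methoxyphenyl)ethan-1-one | CC(=O)c1ccccc1OC | starting material
2 | (2-carboxyethyl)triphenylphosphonium bromide | OC(=O)CC[P+](c1ccccc1)(c1ccccc1)c1ccccc1.[Br-] | starting material
3 | (E)-4-(2-methoxyphenyl)pent-3-enoic acid | C/C(=C\CC(=O)O)c1ccccc1OC | intermediate
4 | (R)-4-(2-methoxyphenyl)pentanoic acid | OC(=O)CC[C@@H](C)c1ccccc1OC | intermediate
5 | (R)-5-methoxy-4-methyl-3,4-dihydronaphthalen-1(2H)-one | O=C1CC[C@@H](C)c2c(OC)cccc21 | intermediate
6 | (1S,4R)-5-methoxy-4-methyl-1,2,3,4-tetrahydronaphthalen-1-ol (cis) | O[C@H]1CC[C@@H](C)c2c(OC)cccc21 | intermediate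
7 | (1S,4R)-5-methoxy-4-methyl-1,2,3,4-tetrahydronaphthalen-1-yl N,N-diisopropylcarbamate | CC(C)N(C(C)C)C(=O)O[C@H]1CC[C@@H](C)c2c(OC)cccc21 | intermediate
8 | (S)-3-bromo-2-methylpropan-1-ol | OC[C@H](C)CBr | starting material
9 | (S)-(3-bromo-2-methylpropoxy)(tert-butyl)dimethylsilane | CC(C)(C)[Si](C)(C)OC[C@H](C)CBr | intermediate
10 | allylmagnesium bromide | C=CC[Mg]Br | starting material
11 | (R)-tert-butyldimethyl[(2-methylhex-5-en-1-yl)oxy]silane | CC(C)(C)[Si](C)(C)OC[C@H](C)CCC=C | intermediate
12 | 9-[(5R)-6-(tert-butyldimethylsilyloxy)-5-methylhexyl]-9-borabicyclo[3.3.1]nonane | CC(C)(C)[Si](C)(C)OC[C@H](C)CCCCB1C2CCCC1CCC2 | intermediate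
13 | (R)-6-(tert-butyldimethylsilyloxy)-5-methylhexan-1-ol | CC(C)(C)[Si](C)(C)OC[C@H](C)CCCCO | intermediate
14 | (R)-6-(tert-butyldimethylsilyloxy)-5-methylhexyl N,N-diisopropylcarbamate | CC(C)(C)[Si](C)(C)OC[C@H](C)CCCCOC(=O)N(C(C)C)C(C)C | intermediate
15 | 2,4,4,5,5-pentamethyl-1,3,2-dioxaborolane (MeBpin) | CB1OC(C)(C)C(C)(C)O1 | starting material
16 | (1S,5R)-6-(tert-butyldimethylsilyloxy)-1-lithio-5-methylhexyl N,N-diisopropylcarbamate (sparteine complex) | CC(C)(C)[Si](C)(C)OC[C@H](C)CCC[C@H]([Li])OC(=O)N(C(C)C)C(C)C | intermediate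
17 | lithium B-methyl boronate complex of 16 with 15 | CC(C)(C)[Si](C)(C)OC[C@H](C)CCC[C@H]([B-]1(C)OC(C)(C)C(C)(C)O1)OC(=O)N(C(C)C)C(C)C.[Li+] | intermediate
18 | tert-butyldimethyl{[(2R,6S)-2-methyl-6-(4,4,5,5-tetramethyl-1,3,2-dioxaborolan-2-yl)heptyl]oxy}silane | CC(C)(C)[Si](C)(C)OC[C@H](C)CCC[C@H](C)B1OC(C)(C)C(C)(C)O1 | intermediate
19 | (1S,4R)-1-lithio-5-methoxy-4-methyl-1,2,3,4-tetrahydronaphthalen-1-yl N,N-diisopropylcarbamate | CC(C)N(C(C)C)C(=O)O[C@@]1([Li])CC[C@@H](C)c2c(OC)cccc21 | intermediate
20 | lithium boronate complex of 19 with 18 | CC(C)N(C(C)C)C(=O)O[C@@]1([B-]3(OC(C)(C)C(C)(C)O3)[C@@H](C)CCC[C@@H](C)CO[Si](C)(C)C(C)(C)C)CC[C@@H](C)c2c(OC)cccc21.[Li+] | intermediate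
21 | tert-butyl{[(2R,6S)-6-[(1S,4R)-5-methoxy-4-methyl-1-(4,4,5,5-tetramethyl-1,3,2-dioxaborolan-2-yl)-1,2,3,4-tetrahydronaphthalen-1-yl]-2-methylheptyl]oxy}dimethylsilane | CC(C)(C)[Si](C)(C)OC[C@H](C)CCC[C@H](C)[C@]1(B3OC(C)(C)C(C)(C)O3)CC[C@@H](C)c2c(OC)cccc21 | intermediate
22 | (2R,6S)-6-[(1S,4R)-5-methoxy-4-methyl-1,2,3,4-tetrahydronaphthalen-1-yl]-2-methylheptan-1-ol | OC[C@H](C)CCC[C@H](C)[C@@H]1CC[C@@H](C)c2c(OC)cccc21 | intermediate
23 | (2R,6S)-6-[(1S,4R)-8-bromo-5-methoxy-4-methyl-1,2,3,4-tetrahydronaphthalen-1-yl]-2-methylheptan-1-ol | OC[C@H](C)CCC[C@H](C)[C@@H]1CC[C@@H](C)c2c(OC)ccc(Br)c21 | intermediate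
24 | lithium alkoxide–C8 aryllithium derived from 23 | [Li]OC[C@H](C)CCC[C@H](C)[C@@H]1CC[C@@H](C)c2c(OC)ccc([Li])c21 | intermediate
25 | (5R,8S)-8-[(2S,6R)-7-hydroxy-6-methylheptan-2-yl]-4-methoxy-5-methyl-5,6,7,8-tetrahydronaphthalene-1-carboxylic acid | OC[C@H](C)CCC[C@H](C)[C@@H]1CC[C@@H](C)c2c(OC)ccc(C(=O)O)c21 | intermediate
26 | (5R,8S)-4-hydroxy-8-[(2S,6R)-7-hydroxy-6-methylheptan-2-yl]-5-methyl-5,6,7,8-tetrahydronaphthalene-1-carboxylic acid | OC[C@H](C)CCC[C@H](C)[C@@H]1CC[C@@H](C)c2c(O)ccc(C(=O)O)c21 | intermediate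
27 | 4-methylpent-3-enoic acid | CC(C)=CCC(=O)O | starting material
28 | (5R,8S)-4-hydroxy-5-methyl-8-[(2S,6R)-6-methyl-7-(4-methylpent-3-enoyloxy)heptan-2-yl]-5,6,7,8-tetrahydronaphthalene-1-carboxylic acid | CC(C)=CCC(=O)OC[C@H](C)CCC[C@H](C)[C@@H]1CC[C@@H](C)c2c(O)ccc(C(=O)O)c21 | target

Total step count: 16
Longest linear sequence: 11 steps (steps 1–5 then 11–16; the side-chain branch, steps 6–10 then 11–16, is equally long)

Steps most likely to fail

1. Step 11. Boronate formation between the tertiary benzylic lithium compound and the α-branched secondary boronic ester may be slow or reversible, which would return protonated carbamate or erode the stereochemical fidelity at C1. The fallback reverses the roles of the partners and also avoids the hindered tertiary boronic ester of step 12. It sets out from ketone 5 and carbamate 14 and comes back at alcohol 22. Ketone 5 is reduced with the enantiomeric catalyst RuCl(p-cymene)[(R,R)-TsDPEN] to the trans alcohol (1R,4R)-5-methoxy-4-methyl-1,2,3,4-tetrahydronaphthalen-1-ol F1, which is carbamoylated to (1R,4R)-5-methoxy-4-methyl-1,2,3,4-tetrahydronaphthalen-1-yl N,N-diisopropylcarbamate F2. Lithiation (s-BuLi, Et2O, −78 °C), trapping with pinacolborane and 1,2-hydride shift should replace the C1–O bond by a C1–B bond with retention and give the secondary benzylic boronic ester F3, with boron trans to the C4 methyl. Carbamate 14, lithiated with s-BuLi/(+)-sparteine, is then homologated with F3: the ring carbon migrates with retention and forms the same C1–side-chain bond in the α-boryl coupling product F4, whose boron sits where the methyl group has to be. Matteson homologation with (chloromethyl)lithium gives the primary boronic ester F5. Photoredox protodeboronation of its phenyllithium ate complex then turns C–CH2B into C–CH3 and gives the silyl ether F6. TBAF converts F6 into 22.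

2. Step 16. The enzyme may acylate the β-branched primary alcohol too slowly, or the acylation may spill over to the phenol, in a substrate that also carries a free carboxylic acid. The fallback changes the order of the last two operations so that the phenol stays masked during esterification. It sets out from 25 and comes back at 28. Acid 27 is converted with oxalyl chloride into 4-methylpent-3-enoyl chloride F7, which acylates the primary alcohol of 25 in CH2Cl2/pyridine at −20 °C; the mixed anhydride formed at the aryl carboxyl group is hydrolysed on aqueous work-up. This should give the methyl ether ester F8. The aryl methyl ether of F8 is then cleaved with BCl3/n-Bu4NI in CH2Cl2 at −78 to 0 °C, conditions chosen to spare the alkyl ester and the trisubstituted alkene, to give 28.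

3. Step 2 (with the alkene geometry from step 1). Incomplete E/Z control in the Wittig reaction or weaker face selection caused by the ortho-methoxy group would lower the enantiomeric purity at C4. The fallback resolves C4 at the alcohol stage instead. It sets out from 3 and comes back at 6. Acid 3, in any E/Z ratio, is hydrogenated over Pd/C to racemic 4-(2-methoxyphenyl)pentanoic acid F9, which is cyclised with PPA to racemic 5-methoxy-4-methyl-3,4-dihydronaphthalen-1(2H)-one F10. The transfer hydrogenation of step 4 then sets C1 as S in both enantiomers. The cis alcohol 6 (from the R ketone) is separated by chromatography from its trans diastereomer (1S,4S)-5-methoxy-4-methyl-1,2,3,4-tetrahydronaphthalen-1-ol F11 (from the S ketone).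

Further compounds
F1 | step 11 | (1R,4R)-5-methoxy-4-methyl-1,2,3,4-tetrahydronaphthalen-1-ol | O[C@@H]1CC[C@@H](C)c2c(OC)cccc21
F2 | step 11 | (1R,4R)-5-methoxy-4-methyl-1,2,3,4-tetrahydronaphthalen-1-yl N,N-diisopropylcarbamate | CC(C)N(C(C)C)C(=O)O[C@@H]1CC[C@@H](C)c2c(OC)cccc21
F3 | step 11 | 2-[(1R,4R)-5-methoxy-4-methyl-1,2,3,4-tetrahydronaphthalen-1-yl]-4,4,5,5-tetramethyl-1,3,2-dioxaborolane | CC3(C)OB(OC3(C)C)[C@@H]1CC[C@@H](C)c2c(OC)cccc21
F4 | step 11 | tert-butyl{[(2R,6S)-6-[(1S,4R)-5-methoxy-4-methyl-1,2,3,4-tetrahydronaphthalen-1-yl]-2-methyl-6-(4,4,5,5-tetramethyl-1,3,2-dioxaborolan-2-yl)hexyl]oxy}dimethylsilane | CC(C)(C)[Si](C)(C)OC[C@H](C)CCC[C@H](B3OC(C)(C)C(C)(C)O3)[C@@H]1CC[C@@H](C)c2c(OC)cccc21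
F5 | step 11 | tert-butyl{[(2R,6S)-6-[(1S,4R)-5-methoxy-4-methyl-1,2,3,4-tetrahydronaphthalen-1-yl]-2-methyl-7-(4,4,5,5-tetramethyl-1,3,2-dioxaborolan-2-yl)heptyl]oxy}dimethylsilane | CC(C)(C)[Si](C)(C)OC[C@H](C)CCC[C@H](CB3OC(C)(C)C(C)(C)O3)[C@@H]1CC[C@@H](C)c2c(OC)cccc21
F6 | step 11 | tert-butyl{[(2R,6S)-6-[(1S,4R)-5-methoxy-4-methyl-1,2,3,4-tetrahydronaphthalen-1-yl]-2-methylheptyl]oxy}dimethylsilane | CC(C)(C)[Si](C)(C)OC[C@H](C)CCC[C@H](C)[C@@H]1CC[C@@H](C)c2c(OC)cccc21
F7 | step 16 | 4-methylpent-3-enoyl chloride | CC(C)=CCC(Cl)=O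
F8 | step 16 | (5R,8S)-4-methoxy-5-methyl-8-[(2S,6R)-6-methyl-7-(4-methylpent-3-enoyloxy)heptan-2-yl]-5,6,7,8-tetrahydronaphthalene-1-carboxylic acid | CC(C)=CCC(=O)OC[C@H](C)CCC[C@H](C)[C@@H]1CC[C@@H](C)c2c(OC)ccc(C(=O)O)c21
F9 | step 2 | racemic 4-(2-methoxyphenyl)pentanoic acid | OC(=O)CCC(C)c1ccccc1OC
F10 | step 2 | racemic 5-methoxy-4-methyl-3,4-dihydronaphthalen-1(2H)-one | O=C1CCC(C)c2c(OC)cccc21
F11 | step 2 | (1S,4S)-5-methoxy-4-methyl-1,2,3,4-tetrahydronaphthalen-1-ol | O[C@H]1CC[C@H](C)c2c(OC)cccc21
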